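A racemic substrate meets a single-handed reagent, and in the south run 31.1 % of it is still not product at 60.0 h.

| setting | south | west | grey | amber | red | violet |
|---|---|---|---|---|---|---|
| left-handed substrate | 0.52 M | 0.52 M | 0.52 M | 0.52 M | 0.52 M | 0.52 M |
| right-handed substrate | 0.52 M | 0.52 M | 0.52 M | 0.52 M | 0.52 M | 0.52 M |
| reagent | 1.4 M | 1.4 M | 2.08 M | 2.08 M | 2.08 M | 2.08 M |
| temperature | 18 °C | 45 °C | 30 °C | 55 °C | 5 °C |  |
| remark | run made earlier | run made earlier |  |  |  | at 55 °C until 40 h, from then on at 5 °C |
| time |  |  | 50 h | 50 h | 50 h | 50 h |

| run | time / h | left-handed product / % | right-handed product / % |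
|---|---|---|---|
| south | 8.00 | 10.7 | 6.7 |
| south | 15.0 | 16.1 | 12.6 |
| south | 20.0 | 23.2 | 14.9 |
| south | 25.0 | 26.3 | 18.1 |
| south | 40.0 | 36.1 | 21.7 |
| south | 50.0 | 37.9 | 24.9 |
| south | 60.0 | 41.2 | 27.7 |
| west | 2.00 | 25.7 | 27.2 |
| west | 4.00 | 35.4 | 37.4 |
| west | 6.00 | 40.0 | 42.8 |
| west | 8.00 | 42.2 | 45.2 |
| west | 10.0 | 42.2 | 47.5 |
| west | 12.0 | 44.8 | 47.0 |
| west | 15.0 | 45.6 | 48.7 |

(scatter of a reading: 1 percentage point)

- reagent is single-handed; left-handed substrate and right-handed substrate are mirror images of each other, charged as a racemate, each of them at the stated concentration
- the analysis behind the earlier runs scatters by 1 percentage point, standard deviation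
- candidate steps: left-handed substrate <-> achiral form; right-handed substrate <-> achiral form; reagent + right-handed substrate -> right-handed product; reagent + left-handed substrate -> left-handed product; reagent -> decomposition product
- an excess is the difference of the two amounts in percent of their sum
- an excess is below zero if the other one leads
- the handed part of reagent does not stay in what it makes, so the products of the two hands are mirror images too

1. which flask leads in excess of left-handed product over right-handed product ("all alike" within 1.5 percentage points) (grey / amber / red / violet / all alike)
2. excess of left-handed product over right-handed product at the end, grey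
3. excess of left-handed product over right-handed product at the end, amber
4. excess of left-handed product over right-handed product at the end, red
5. excess of left-handed product over right-handed product at the end, violet

That leftover doesn't fit the excess. If each hand kept to itself, the south run would hold 8.80 % of left-handed substrate against 22.3 % of right-handed substrate, and left-handed product should fall behind. Yet the excess reads 18.5 % at 25.0 h and 19.6 % at 60.0 h. So I take it that the hands cross through the achiral form and stay level, which is dynamic kinetic resolution.

The product ratio s, the selectivity factor, then reads as a ratio of rate constants: 1.49 at the last reading of the south run and 0.936 at the last reading of the west run. The excess is s less one over s plus one. I assume ln s is straight in reciprocal absolute temperature. The two runs give 1590 K, my hand slope: the rise of ln s per unit of reciprocal temperature.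

From the south run I reckon s = 1.20 for grey, so 9.03 %. For amber, s = 0.804, so −10.8 %. For red, s = 1.92, so 31.5 %, and red leads.

Violet ends at red's temperature, but I expect amber's excess. The west run is cooler than violet's first stage and has less reagent, yet it reads 94.3 % as product by 15.0 h, sooner than violet's change at 40 h. Each candidate step that makes a product runs one way.

The forecast, close to mine but not the same, says 8.5 %, −10 %, 30 % and −10 % for grey, amber, red and violet, with red leading: “Violet is finished well before cooling”.

The flasks give 8.65 %, −12.1 %, 31.7 % and −12.1 %, and red leads.

    left-handed substrate ⇌ achiral form (K = 0.213, k = 0.00434 min⁻¹, Ea = 93.0 kJ mol⁻¹, ΔH = −15.0 kJ mol⁻¹)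
    right-handed substrate ⇌ achiral form (K = 0.213, k = 0.00434 min⁻¹, Ea = 93.0 kJ mol⁻¹, ΔH = −15.0 kJ mol⁻¹)
    reagent + right-handed substrate → right-handed product (k = 5.19 × 10⁻⁵ M⁻¹ min⁻¹, Ea = 89.0 kJ mol⁻¹)
    reagent + left-handed substrate → left-handed product (k = 1.02 × 10⁻⁴ M⁻¹ min⁻¹, Ea = 75.0 kJ mol⁻¹)
    reagent → decomposition product (k = 2.51 × 10⁻⁷ min⁻¹, Ea = 120 kJ mol⁻¹)
    (constants at 5 °C)

The forecast holds. In red, at the start, left-handed substrate goes to left-handed product at 0.049 of its forward rate to achiral form, and that step alone, both ways together, relaxes with a half-life of 0.467 h. Now take the red flask at −10 °C. The hand slope gives s = 2.66, so 45.3 %. That flask gives 46.2 %, from 4.17 % of left-handed product and 1.54 % of right-handed product at the end.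

The readings come from a simulation from invented constants; the scatter is artificial.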